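The succinate core C1(ester)–C2(aryl)–C3(benzyl)–C4(acid) is cut at C3–C4 and at C2–aryl. Both cuts rest on one oxetan-2-one ring (O–C2–C3–C4): it carries the C4 carboxyl on C3 as an acyl–oxygen bond and turns the C2 oxygen into a leaving group. The key step inserts carbon monoxide into the C3–O bond of a trans-glycidic ester, forming C3–C4 and C4–O and inverting C3 to give the cis-β-lactone. Its precursor is methyl (2S,3R)-3-(arylmethyl)oxirane-2-carboxylate carrying the silylated prenylphenol, made by Sharpless epoxidation. An aryl cuprate then opens the lactone at C2 with inversion, freeing the C4 acid beside the C1 methyl ester.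

Key step: step 10

Remarks: chain numbering C1 (ester carbonyl), C2 (aryl-bearing), C3 (benzyl-bearing), C4 (acid carbonyl) is used throughout and coincides with the ring locants of 11–14. TBS = tert-butyldimethylsilyl, prenyl = 3-methylbut-2-enyl. Assumption: (4-bromophenoxy)(tert-butyl)dimethylsilane 15 is bought as such (catalogue compound).

Step 1
Reactants: 1 4-hydroxybenzaldehyde; 2 1-bromo-3-methylbut-2-ene (prenyl bromide)
Product: 3 4-hydroxy-3-prenylbenzaldehyde
Conditions: aq. KOH (1.1 equiv), H2O, rt
Reagents that add atoms: none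
Why: C-alkylation of a phenoxide in water (hydrogen bonding to the phenoxide oxygen steers the allylic bromide to the ring carbon) is the known ortho-prenylation of phenols, and the para position is blocked by the formyl group so only the ortho carbon can react.

Step 2
Reactants: 3 4-hydroxy-3-prenylbenzaldehyde
Product: 4 4-(TBS-oxy)-3-prenylbenzaldehyde
Conditions: TBSCl, imidazole, DMF, rt
Reagents that add atoms: tert-butyldimethylsilyl chloride CC(C)(C)[Si](C)(C)Cl
Why: Imidazole-promoted O-silylation of the phenol is routine and gives an ether that should survive the hydride, Grignard, peroxide and Lewis-acid steps that follow.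

Step 3
Reactants: 4 4-(TBS-oxy)-3-prenylbenzaldehyde
Product: 5 [4-(TBS-oxy)-3-prenylphenyl]methanol
Conditions: NaBH4, MeOH, 0 °C
Reagents that add atoms: none
Why: Borohydride reduction of the aryl aldehyde is fast at 0 °C and should leave the aryl silyl ether and the trisubstituted alkene untouched.

Step 4
Reactants: 5 [4-(TBS-oxy)-3-prenylphenyl]methanol
Product: 6 [4-(bromomethyl)-2-prenylphenoxy](tert-butyl)dimethylsilane
Conditions: CBr4, PPh3, CH2Cl2, 0 °C
Reagents that add atoms: carbon tetrabromide BrC(Br)(Br)Br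
Why: The Appel reaction converts the benzylic alcohol into the bromide under neutral conditions with no free HBr, so the prenyl alkene and the silyl ether should be spared.

Step 5
Reactants: 6 [4-(bromomethyl)-2-prenylphenoxy](tert-butyl)dimethylsilane; 7 prop-2-yn-1-ol
Product: 9 4-[4-(TBS-oxy)-3-prenylphenyl]but-2-yn-1-ol, via propargyl alcohol bis(bromomagnesium) salt 8 (not isolated)
Conditions: 7 (2 equiv), EtMgBr (4 equiv), THF, 0 °C → rt; CuCl (10 mol %), then 6, THF, 50 °C; aq. NH4Cl
Reagents that add atoms: none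
Why: Copper-catalysed sp–sp3 coupling of an alkynyl Grignard reagent with a benzylic bromide is established for the O,C-dimagnesium derivative of propargyl alcohol, which is too weak a nucleophile at silicon to attack the silyl ether.

Step 6
Reactants: 9 4-[4-(TBS-oxy)-3-prenylphenyl]but-2-yn-1-ol
Product: 10 (E)-4-[4-(TBS-oxy)-3-prenylphenyl]but-2-en-1-ol
Conditions: Red-Al, THF, 0 °C → rt; aq. Rochelle salt
Reagents that add atoms: none
Why: Alkoxide-directed trans-hydroalumination of a propargylic alcohol followed by protonolysis gives the E-allylic alcohol only, and the isolated prenyl alkene is not reduced.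

Step 7
Reactants: 10 (E)-4-[4-(TBS-oxy)-3-prenylphenyl]but-2-en-1-ol
Product: 11 [(2R,3R)-3-{[4-(TBS-oxy)-3-prenylphenyl]methyl}oxiran-2-yl]methanol
Conditions: Ti(OiPr)4 (10 mol %), D-(−)-diisopropyl tartrate (12 mol %), t-BuOOH (decane), 4 Å MS, CH2Cl2, −20 °C
Reagents that add atoms: tert-butyl hydroperoxide CC(C)(C)OO
Why: In the Katsuki–Sharpless asymmetric epoxidation the titanium-bound allylic alkoxide receives oxygen syn on the face selected by the tartrate, and the D-(−) ligand (opposite in sense to the L-(+) ligand, which gives 2S,3S epoxy alcohols from E-3-alkyl allylic alcohols) sets C2 and C3 both R in a trans epoxide, while the prenyl alkene, not allylic to a hydroxyl, does not react.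

Step 8
Reactants: 11 [(2R,3R)-3-{[4-(TBS-oxy)-3-prenylphenyl]methyl}oxiran-2-yl]methanol
Product: 12 (2S,3R)-3-{[4-(TBS-oxy)-3-prenylphenyl]methyl}oxirane-2-carboxylic acid
Conditions: TEMPO (20 mol %), PhI(OAc)2 (2.2 equiv), MeCN/H2O 1:1, rt
Reagents that add atoms: water O
Why: Oxoammonium (TEMPO/PhI(OAc)2) oxidation takes the primary alcohol through the aldehyde hydrate to the acid without attacking the epoxide, the alkene or the aryl silyl ether, and no bond at a stereocentre is broken, the C2 descriptor changing from R to S only because the carboxyl now outranks C3.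

Step 9
Reactants: 12 (2S,3R)-3-{[4-(TBS-oxy)-3-prenylphenyl]methyl}oxirane-2-carboxylic acid
Product: 13 methyl (2S,3R)-3-{[4-(TBS-oxy)-3-prenylphenyl]methyl}oxirane-2-carboxylate
Conditions: TMSCHN2, PhMe/MeOH 4:1, 0 °C (crude acid used at once)
Reagents that add atoms: (trimethylsilyl)diazomethane C[Si](C)(C)C=[N+]=[N-]
Why: Diazoalkane O-methylation of the carboxylic acid is neutral and fast, so the acid-sensitive glycidic acid, the silyl ether and both stereocentres should be preserved.

Step 10
Reactants: 13 methyl (2S,3R)-3-{[4-(TBS-oxy)-3-prenylphenyl]methyl}oxirane-2-carboxylate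
Product: 14 methyl (2S,3S)-3-{[4-(TBS-oxy)-3-prenylphenyl]methyl}-4-oxooxetane-2-carboxylate
Conditions: [(salph)Al(THF)2][Co(CO)4] (5 mol %), CO (60 bar), THF, 50 °C
Reagents that add atoms: carbon monoxide [C-]#[O+]
Why: The aluminium cation binds the epoxide oxygen and tetracarbonylcobaltate opens the C3–O bond from the rear, CO then migrates into the new C3–Co bond with retention, and the aluminium-bound C2 alkoxide attacks the acylcobalt, expelling cobaltate and regenerating the ion pair. This is the known Lewis acid/cobaltate ring-expansion carbonylation of epoxides, which converts trans-2,3-disubstituted oxiranes into cis-β-lactones; on a 3-alkyl glycidic ester the regiochemistry is a reasoned expectation, not an established result. The oxetan-2-one ring closes by 4-exo-trig acyl substitution of the C2 oxygen on C4. C3 becomes S through the single SN2 inversion, the trajectory being fixed by the breaking C3–O bond, while C2 keeps its C–O bond and configuration, so the 2S,3R trans-epoxide should give only the 2S,3S cis-lactone. The step needs cobaltate attack at C3 and not at C2, which the ester should secure by withdrawing electron density from C2 and so destabilising the partial positive charge that develops there in a Lewis-acid-activated opening. The aryl silyl ether, the isolated trisubstituted alkene and the methyl ester should be inert to the catalyst under these conditions.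

Step 11
Reactants: 14 methyl (2S,3S)-3-{[4-(TBS-oxy)-3-prenylphenyl]methyl}-4-oxooxetane-2-carboxylate; 15 (4-bromophenoxy)(tert-butyl)dimethylsilane
Product: 18 (2S,3S)-3-[4-(TBS-oxy)phenyl]-2-{[4-(TBS-oxy)-3-prenylphenyl]methyl}-4-methoxy-4-oxobutanoic acid, via arylmagnesium bromide 16 (not isolated), via bromomagnesium diarylcuprate 17 (not isolated)
Conditions: 15, Mg, THF, reflux; CuBr·SMe2 (0.5 equiv per ArMgBr), THF/Me2S, −40 °C; then 14, −40 → −20 °C; aq. NH4Cl
Reagents that add atoms: none
Why: Organocuprates open β-lactones by SN2 attack at the oxygen-bearing ring carbon (alkyl–oxygen cleavage) with inversion, here favoured by ring strain and by the adjacent ester, so the aryl group should enter C2 anti to the departing carboxylate to give 2S and release the C4 acid with C3 untouched.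

Step 12
Reactants: 18 (2S,3S)-3-[4-(TBS-oxy)phenyl]-2-{[4-(TBS-oxy)-3-prenylphenyl]methyl}-4-methoxy-4-oxobutanoic acid
Product: 19 Asperteretal G2, (2S,3S)-3-(4-hydroxyphenyl)-2-{[4-hydroxy-3-prenylphenyl]methyl}-4-methoxy-4-oxobutanoic acid
Conditions: TBAF/AcOH (1:1.2, 2.5 equiv), THF, 0 °C
Reagents that add atoms: none
Why: Fluoride cleaves both aryl silyl ethers, and the acetic acid buffer should prevent base-induced epimerisation of the acidic C2–H (α to ester and aryl) and also avoids strong acid, which would cyclise the ortho-prenylphenol to a chroman.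

Compound list

1 | 4-hydroxybenzaldehyde | O=Cc1ccc(O)cc1 | starting material
2 | 1-bromo-3-methylbut-2-ene | CC(C)=CCBr | starting material
3 | 4-hydroxy-3-(3-methylbut-2-enyl)benzaldehyde | O=Cc1ccc(O)c(CC=C(C)C)c1 | intermediate
4 | 4-(tert-butyldimethylsilyloxy)-3-(3-methylbut-2-enyl)benzaldehyde | O=Cc1ccc(O[Si](C)(C)C(C)(C)C)c(CC=C(C)C)c1 | intermediate
5 | [4-(tert-butyldimethylsilyloxy)-3-(3-methylbut-2-enyl)phenyl]methanol | OCc1ccc(O[Si](C)(C)C(C)(C)C)c(CC=C(C)C)c1 | intermediate
6 | [4-(bromomethyl)-2-(3-methylbut-2-enyl)phenoxy](tert-butyl)dimethylsilane | BrCc1ccc(O[Si](C)(C)C(C)(C)C)c(CC=C(C)C)c1 | intermediate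
7 | prop-2-yn-1-ol | OCC#C | starting material
8 | bromomagnesium 3-(bromomagnesio)prop-2-yn-1-olate | Br[Mg]OCC#C[Mg]Br | intermediate (not isolated)
9 | 4-[4-(tert-butyldimethylsilyloxy)-3-(3-methylbut-2-enyl)phenyl]but-2-yn-1-ol | OCC#CCc1ccc(O[Si](C)(C)C(C)(C)C)c(CC=C(C)C)c1 | intermediate
10 | (E)-4-[4-(tert-butyldimethylsilyloxy)-3-(3-methylbut-2-enyl)phenyl]but-2-en-1-ol | OC/C=C/Cc1ccc(O[Si](C)(C)C(C)(C)C)c(CC=C(C)C)c1 | intermediate
11 | [(2R,3R)-3-{[4-(tert-butyldimethylsilyloxy)-3-(3-methylbut-2-enyl)phenyl]methyl}oxiran-2-yl]methanol | OC[C@H]1O[C@@H]1Cc1ccc(O[Si](C)(C)C(C)(C)C)c(CC=C(C)C)c1 | intermediate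
12 | (2S,3R)-3-{[4-(tert-butyldimethylsilyloxy)-3-(3-methylbut-2-enyl)phenyl]methyl}oxirane-2-carboxylic acid | OC(=O)[C@H]1O[C@@H]1Cc1ccc(O[Si](C)(C)C(C)(C)C)c(CC=C(C)C)c1 | intermediate
13 | methyl (2S,3R)-3-{[4-(tert-butyldimethylsilyloxy)-3-(3-methylbut-2-enyl)phenyl]methyl}oxirane-2-carboxylate | COC(=O)[C@H]1O[C@@H]1Cc1ccc(O[Si](C)(C)C(C)(C)C)c(CC=C(C)C)c1 | intermediate
14 | methyl (2S,3S)-3-{[4-(tert-butyldimethylsilyloxy)-3-(3-methylbut-2-enyl)phenyl]methyl}-4-oxooxetane-2-carboxylate | COC(=O)[C@H]1OC(=O)[C@H]1Cc1ccc(O[Si](C)(C)C(C)(C)C)c(CC=C(C)C)c1 | intermediate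
15 | (4-bromophenoxy)(tert-butyl)dimethylsilane | CC(C)(C)[Si](C)(C)Oc1ccc(Br)cc1 | starting material
16 | [4-(tert-butyldimethylsilyloxy)phenyl]magnesium bromide | CC(C)(C)[Si](C)(C)Oc1ccc([Mg]Br)cc1 | intermediate (not isolated)
17 | bromomagnesium bis[4-(tert-butyldimethylsilyloxy)phenyl]cuprate | CC(C)(C)[Si](C)(C)Oc1ccc([Cu-]c2ccc(O[Si](C)(C)C(C)(C)C)cc2)cc1.[Mg+]Br | intermediate (not isolated)
18 | (2S,3S)-3-[4-(tert-butyldimethylsilyloxy)phenyl]-2-{[4-(tert-butyldimethylsilyloxy)-3-(3-methylbut-2-enyl)phenyl]methyl}-4-methoxy-4-oxobutanoic acid | COC(=O)[C@H](c1ccc(O[Si](C)(C)C(C)(C)C)cc1)[C@H](Cc1ccc(O[Si](C)(C)C(C)(C)C)c(CC=C(C)C)c1)C(=O)O | intermediate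
19 | Asperteretal G2, (2S,3S)-3-(4-hydroxyphenyl)-2-{[4-hydroxy-3-(3-methylbut-2-enyl)phenyl]methyl}-4-methoxy-4-oxobutanoic acid | COC(=O)[C@H](c1ccc(O)cc1)[C@H](Cc1ccc(O)c(CC=C(C)C)c1)C(=O)O | target

Total step count: 12. Longest linear sequence: 12 steps (1 → 19); 15 enters at step 11.

Steps most likely to fail

Step 10. The risk is regiochemical leakage, with cobaltate attacking C2 instead of C3 to give the isomeric lactone. Lewis-acid-induced rearrangement of the glycidate to a carbonyl compound, or catalyst inhibition by chelation, are the other failure processes. The fallback builds the same lactone by enolate alkylation and invertive lactonisation, sets out from 6 and returns at 14. Commercial (R)-malic acid, OC(=O)[C@H](O)CC(=O)O, is treated with trifluoroacetic anhydride and then methanol, which opens the O-trifluoroacetyl anhydride at the carbonyl next to the oxygen and gives (R)-malic acid 1-methyl ester F1. The free C4 acid is esterified with tert-butyl 2,2,2-trichloroacetimidate to 4-tert-butyl 1-methyl (R)-malate F2. Its alkoxide–enolate dianion (LiHMDS, 2.2 equiv, THF, −78 → −20 °C) is alkylated by 6 anti to the alkoxide (Seebach–Fráter alkylation), which should give 4-tert-butyl 1-methyl (2R,3S)-2-hydroxy-3-(arylmethyl)butanedioate F3. TMSOTf/2,6-lutidine followed by aqueous work-up removes the tert-butyl ester without protic acid to give the (2R,3S)-hydroxy acid F4. Mitsunobu lactonisation (PPh3, DIAD, THF, −78 °C → rt) activates the C2 hydroxyl, and the C4 carboxylate displaces it with inversion to give the 2S,3S cis-lactone 14.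

Step 11. The risk is addition of the aryl metal to the lactone carbonyl (acyl–oxygen cleavage), or electron-transfer reduction of the C2–O bond, in place of SN2 displacement at C2. The fallback moves the displacement to an acyclic triflate, sets out from 14 and returns at 18. Lanthanide-alkoxide-catalysed alcoholysis with allyl alcohol (cat. La(OiPr)3, THF, 0 °C) opens the lactone at the acyl carbon with retention at C2 to give 4-allyl 1-methyl (2S,3S)-2-hydroxy-3-(arylmethyl)butanedioate F5. Tf2O/2,6-lutidine at −78 °C gives the C2 triflate F6. Cuprate 17 displaces the triflate with inversion, with no strained acyl group competing, to give 4-allyl 1-methyl (2S,3S)-2-[4-(TBS-oxy)phenyl]-3-(arylmethyl)butanedioate F7. Pd(PPh3)4/morpholine removes the allyl ester to give 18.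

Step 5. The risk is Wurtz-type homocoupling of the electron-rich benzylic bromide, or base-induced propargyl–allenyl isomerisation of the skipped aryl-alkyne. The fallback forms the benzyl–alkenyl bond by palladium catalysis, sets out from 6 and 7 and returns at 10. Radical hydrostannation of 7 (Bu3SnH, AIBN, 80 °C, minor isomers removed by chromatography) gives (E)-3-(tributylstannyl)prop-2-en-1-ol F8. Stille coupling of F8 with 6 (Pd2(dba)3, AsPh3, THF, 55 °C) proceeds with retention of alkene geometry and should give 10 directly, which also bypasses step 6.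

Further compounds

F1 | step 10 | (R)-malic acid 1-methyl ester, (3R)-3-hydroxy-4-methoxy-4-oxobutanoic acid | COC(=O)[C@H](O)CC(=O)O
F2 | step 10 | 4-tert-butyl 1-methyl (2R)-2-hydroxybutanedioate | COC(=O)[C@H](O)CC(=O)OC(C)(C)C
F3 | step 10 | 4-tert-butyl 1-methyl (2R,3S)-2-hydroxy-3-{[4-(tert-butyldimethylsilyloxy)-3-(3-methylbut-2-enyl)phenyl]methyl}butanedioate | COC(=O)[C@H](O)[C@H](Cc1ccc(O[Si](C)(C)C(C)(C)C)c(CC=C(C)C)c1)C(=O)OC(C)(C)C
F4 | step 10 | (2S,3R)-3-hydroxy-4-methoxy-4-oxo-2-{[4-(tert-butyldimethylsilyloxy)-3-(3-methylbut-2-enyl)phenyl]methyl}butanoic acid (chain C2 R, C3 S) | COC(=O)[C@H](O)[C@H](Cc1ccc(O[Si](C)(C)C(C)(C)C)c(CC=C(C)C)c1)C(=O)O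
F5 | step 11 | 4-allyl 1-methyl (2S,3S)-2-hydroxy-3-{[4-(tert-butyldimethylsilyloxy)-3-(3-methylbut-2-enyl)phenyl]methyl}butanedioate | COC(=O)[C@@H](O)[C@H](Cc1ccc(O[Si](C)(C)C(C)(C)C)c(CC=C(C)C)c1)C(=O)OCC=C
F6 | step 11 | 4-allyl 1-methyl (2S,3S)-3-{[4-(tert-butyldimethylsilyloxy)-3-(3-methylbut-2-enyl)phenyl]methyl}-2-(trifluoromethylsulfonyloxy)butanedioate | COC(=O)[C@@H](OS(=O)(=O)C(F)(F)F)[C@H](Cc1ccc(O[Si](C)(C)C(C)(C)C)c(CC=C(C)C)c1)C(=O)OCC=C
F7 | step 11 | 4-allyl 1-methyl (2S,3S)-2-[4-(tert-butyldimethylsilyloxy)phenyl]-3-{[4-(tert-butyldimethylsilyloxy)-3-(3-methylbut-2-enyl)phenyl]methyl}butanedioate | COC(=O)[C@H](c1ccc(O[Si](C)(C)C(C)(C)C)cc1)[C@H](Cc1ccc(O[Si](C)(C)C(C)(C)C)c(CC=C(C)C)c1)C(=O)OCC=C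
F8 | step 5 | (E)-3-(tributylstannyl)prop-2-en-1-ol | OC/C=C/[Sn](CCCC)(CCCC)CCCC
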